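**Easy step.** In the birch run the solid L reads 0.1% at 1.00 min, so I take dissolving as an opening and the long stretch up to the asked time of the flask as a tail.

- birch: L 0.025 M; D 21 mM (held); run made earlier
- flask: L 0.050 M; D 21 mM (held); time 12 min

birch run (percent of the L charged)

| time / min | X / % | L / % |
|---|---|---|
| 0.200 | 0.4 | 65.5 |
| 0.500 | 6.4 | 29.2 |
| 1.00 | 14.1 | 0.1 |
| 1.50 | 18.0 | 0.4 |
| 2.00 | 18.4 | 0 |
| 3.00 | 17.6 | 0 |
| 4.00 | 17.0 | 0 |

(scatter of a reading: 0.5 percentage points)

- given per volume of solution although it is solid: L
- at the start none of D is in solution
- at the start none of L is in solution

* amount of X at 12 min, in percent of the L charged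
* the change that raises the amount of X at 12 min, in percent of the L charged most ("none" if none brings more than 2 percentage points) (midnight / noon / dusk / autumn / none)
* amount of X at 12 min, in percent of the L charged, after noon

- midnight: doubling the solubility of L, all else as stated
- noon: doubling the saturation concentration of D, all else as stated
- dusk: doubling the transfer coefficient of D, all else as stated
- autumn: doubling the dissolution coefficient of L, all else as stated

**Tail rule.** I assume X is lost by meeting a partner from the same charge, a second-order loss. The reciprocal of [X] then climbs linearly with time, and [X] times time levels off at a value that forgets the charge and the opening. The birch run at 4.00 min gives 17.0 mM·min for [X] times time, the tail product. At 2.00 min it stood at 9.20 mM·min, lower than that, so it is still climbing and I treat it as a floor.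

**Flask estimate.** Dividing by 12 min gives [X] of 1.42 mM in the flask, which is 2.83% of its charge, and I commit to that floor. I take midnight, dusk and autumn to act on the opening, which the rule forgets. Noon touches the tail, so I guess a gain of 1.4 percentage points, reaching 4.25%. That is less than the margin of 2 points, so I choose none.

**The forecast.** It says 11%, and 17% after noon, the change it picks on the ground that “More D should favour X over the side route”, so it parts from my choice.

**Flask result.** The flask gives 4.43%, and the best choice is none: noon adds 1.2 points, reaching 5.58%.

    J + Q ⇌ X (K = 23.0 L mol⁻¹, k = 1.43 L mol⁻¹ s⁻¹)
    D ⇌ Q, rate k2*(csat - [Q]) (kL = 0.0189 s⁻¹)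
    J + X → E (k = 0.496 L mol⁻¹ s⁻¹)
    L ⇌ J, rate k4*(cs4 - [J]) while solid is left; crystals form when [J] > cs4 (solubility = 31.0 mM, k = 0.0273 s⁻¹)

**Reforged link.** The flask's tail product at 12 min is 26.6 mM·min, higher than the 17.0 mM·min read in the birch run at 4.00 min, and this is the value I now carry for the flask's charge. Applied to the same flask read at 8.00 min, it gives 6.64%, and that flask holds 6.76%.

Readings and results were computed with constants of no real substance, noise included.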